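**Retrosynthetic overview**
1. Feature: the cyclobutane C6–C7–C9–C8 (C9 spiro carbon, C8 propyl carbon), in which C7 bears the butenolide carbon C7a and its neighbour C6 bears the ring-B chain C5–C4–C3a. This is the pattern a 2-diazocyclopentanone (ketone carbon C7a, diazo carbon C7) leaves when C6 shifts in a Wolff contraction.
2. Target ⇐ dehydration of a hydroxy lactone ⇐ BuMgBr on the ring-B anhydride ⇐ carbonylation of the ring-B enol triflate ⇐ Dieckmann closure of ring B (C7a–C3a) from the cyclobutane diester.
3. Cyclobutane diester ⇐ photochemical Wolff ring contraction of spiro 2-diazocyclopentanone 19 (forms C6–C7).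
4. 19 ⇐ cyclopentanone built on cyclopent-4-ene-1,3-dione monoketal: C6 by copper-catalysed asymmetric conjugate addition–aldol, C8 by hydrogenation, C9 by aryl addition anti to propyl and ether closure.
5. The C9–O ring is carried as a benzylic ether (phthalan), because a phthalide carboxylate on C9 would be a leaving group β to every C7 enolate the route needs; it is oxidised to the phthalide at the anhydride stage. Ring order: cyclopentane (bought), phthalan, cyclobutane, ring B, anhydride, butenolide.

Key step: step 10

Remark on locants: target locants (C1 lactone carbonyl, C3 ylidene carbon, C3a, C4, C5, C6, C7, C7a, C8, C9) are used for all intermediates; descriptors quoted with them are the CIP descriptors of the compound in question.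

Assumption: the (R,S,S)-configured phosphoramidite is taken to deliver the alkyl group to the enone face that gives the (S)-configured C6 centre; if the sense of induction is the opposite, the mirror-image ligand is used.

**Route**

Step 1
Reactants: 1 cyclopent-4-ene-1,3-dione
Product: 2 8,8-dimethyl-6,10-dioxaspiro[4.5]dec-3-en-2-one
Conditions: 2,2-dimethylpropane-1,3-diol, TsOH·H2O (cat.), benzene, reflux, Dean–Stark trap
Reagents that add atoms: 2,2-dimethylpropane-1,3-diol, OCC(C)(C)CO
Why: Acid-catalysed ketalisation should stop at the monoketal because the remaining carbonyl is then a conjugated, less electrophilic enone.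

Step 2
Reactants: 3 methyl 4-iodobutanoate (two molecules are taken up per molecule of 4)
Product: 4 bis(4-methoxy-4-oxobutyl)zinc
Conditions: Et2Zn (neat, 1.5 equiv per iodide), CuI (0.3 mol %), 50 °C; EtI and excess Et2Zn removed in vacuo at 50 °C (repeated once); toluene solution
Reagents that add atoms: diethylzinc, CC[Zn]CC; methyl 4-iodobutanoate (the second molecule of 3), COC(=O)CCCI
Why: Iodine–zinc exchange of a primary alkyl iodide tolerates the ester and, once EtI and excess Et2Zn are stripped off, should leave a salt-free dialkylzinc in which each zinc carries two ester-bearing alkyl groups (2 RI + Et2Zn → R2Zn + 2 EtI), the form suited to asymmetric copper catalysis.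

Step 3
Reactants: 2 8,8-dimethyl-6,10-dioxaspiro[4.5]dec-3-en-2-one; 4 bis(4-methoxy-4-oxobutyl)zinc; 5 propanal
Product: 7 methyl 4-[(1S,2R)-2-(1-hydroxypropyl)-8,8-dimethyl-3-oxo-6,10-dioxaspiro[4.5]decan-1-yl]butanoate (carbinol epimers), via zinc enolate 6 (not isolated)
Conditions: Cu(OTf)2 (3 mol %), O,O'-(R)-1,1'-binaphthalene-2,2'-diyl N,N-bis[(S)-1-phenylethyl]phosphoramidite (6 mol %), toluene, −45 °C; aq. NH4Cl
Reagents that add atoms: none
Why: Tandem copper-catalysed enantioselective conjugate addition of the dialkylzinc and aldol trapping of the zinc enolate by the aldehyde is known for this enone monoketal; the ligand sets C6, the aldol arm enters trans to the chain, and the carbinol centre is lost in step 4.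

Step 4
Reactants: 7 methyl 4-[(1S,2R)-2-(1-hydroxypropyl)-8,8-dimethyl-3-oxo-6,10-dioxaspiro[4.5]decan-1-yl]butanoate
Product: 9 methyl 4-[(1S,2E)-8,8-dimethyl-3-oxo-2-propylidene-6,10-dioxaspiro[4.5]decan-1-yl]butanoate, via mesylate 8 (not isolated)
Conditions: MsCl, Et3N, CH2Cl2, 0 °C; then DBU, 0 °C → rt
Reagents that add atoms: none
Why: Mesylation and E1cB elimination of the β-hydroxy ketone should give the conjugated (E)-alkylidene ketone, the mesylate leaving far faster than a ketal oxygen.

Step 5
Reactants: 9 methyl 4-[(1S,2E)-8,8-dimethyl-3-oxo-2-propylidene-6,10-dioxaspiro[4.5]decan-1-yl]butanoate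
Product: 10 methyl 4-[(1S,2R)-8,8-dimethyl-3-oxo-2-propyl-6,10-dioxaspiro[4.5]decan-1-yl]butanoate (propyl cis to chain)
Conditions: H2 (1 atm), Rh/Al2O3 (5 wt % Rh), EtOAc, rt
Reagents that add atoms: none
Why: Heterogeneous hydrogenation should deliver hydrogen to the exocyclic alkene from the face opposite the adjacent C6 chain, which sets C8 with propyl cis to the chain, and rhodium on alumina is chosen for its low tendency to move the double bond into the ring.

Step 6
Reactants: 10 methyl 4-[(1S,2R)-8,8-dimethyl-3-oxo-2-propyl-6,10-dioxaspiro[4.5]decan-1-yl]butanoate; 11 (2-bromophenyl)methanol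
Product: 14 methyl 4-[(1S,2R,3S)-3-hydroxy-3-[2-(hydroxymethyl)phenyl]-8,8-dimethyl-2-propyl-6,10-dioxaspiro[4.5]decan-1-yl]butanoate, via dilithio reagent 12 (not isolated), via organocerium reagent 13 (not isolated)
Conditions: 11, n-BuLi (2.1 equiv), THF, −78 °C; CeCl3, −78 °C; then 10, −78 °C; aq. NH4Cl
Reagents that add atoms: none
Why: Bromine–lithium exchange on the lithium alkoxide and transmetalation give a weakly basic arylcerium reagent that should add to the ketone, not the ester, without epimerising C8 and from the face opposite the cis propyl and chain, which sets C9 with oxygen cis to propyl.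

Step 7
Reactants: 14 methyl 4-[(1S,2R,3S)-3-hydroxy-3-[2-(hydroxymethyl)phenyl]-8,8-dimethyl-2-propyl-6,10-dioxaspiro[4.5]decan-1-yl]butanoate
Product: 16 methyl 4-[(3'S,4'R,5'S)-5,5-dimethyl-4'-propyl-3''H-dispiro[1,3-dioxane-2,1'-cyclopentane-3',1''-isobenzofuran]-5'-yl]butanoate, via benzylic mesylate 15 (not isolated)
Conditions: MsCl, Et3N, CH2Cl2, 0 °C → rt
Reagents that add atoms: none
Why: Selective mesylation of the primary benzylic alcohol and 5-exo-tet etherification by the tertiary hydroxyl should close the phthalan, and C9 keeps its configuration because its C–O bond is not broken.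

Step 8
Reactants: 16 methyl 4-[(3'S,4'R,5'S)-5,5-dimethyl-4'-propyl-3''H-dispiro[1,3-dioxane-2,1'-cyclopentane-3',1''-isobenzofuran]-5'-yl]butanoate
Product: 17 methyl 4-[(1S,2R,3S)-4-oxo-2-propyl-3'H-spiro[cyclopentane-1,1'-isobenzofuran]-3-yl]butanoate
Conditions: PPTS (cat.), acetone/H2O (5:1), 45 °C
Reagents that add atoms: water, O
Why: Mild acid-catalysed ketal hydrolysis should release the C7a ketone under conditions too weakly acidic to epimerise the now enolisable C6 centre or to ionise the tertiary benzylic ether.

Step 9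
Reactants: 17 methyl 4-[(1S,2R,3S)-4-oxo-2-propyl-3'H-spiro[cyclopentane-1,1'-isobenzofuran]-3-yl]butanoate
Product: 19 methyl 4-[(1S,2R,3S)-5-diazo-4-oxo-2-propyl-3'H-spiro[cyclopentane-1,1'-isobenzofuran]-3-yl]butanoate, via trifluoroacetyl ketone 18 (not isolated)
Conditions: LiN(SiMe3)2, THF, −78 °C; CF3CO2CH2CF3, −78 °C; 5% aq. HCl; then MsN3, Et3N, H2O (1 equiv), MeCN, rt
Reagents that add atoms: methanesulfonyl azide, CS(=O)(=O)N=[N+]=[N-]
Why: Detrifluoroacetylative diazo transfer should work because kinetic deprotonation takes the only α-methylene (C7) without equilibrating C6, the ether oxygen on C9 is a poor leaving group from that enolate, and the activated 1,3-dicarbonyl then accepts the diazo group under mild amine base.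

Step 10
Reactants: 19 methyl 4-[(1S,2R,3S)-5-diazo-4-oxo-2-propyl-3'H-spiro[cyclopentane-1,1'-isobenzofuran]-3-yl]butanoate
Product: 21 methyl (1R,2R,3S,4R)-3-(4-methoxy-4-oxobutyl)-4-propyl-3'H-spiro[cyclobutane-1,1'-isobenzofuran]-2-carboxylate (ester trans to the chain; the all-cis epimer 22 may accompany it), via ketene 20 (not isolated)
Conditions: hν (medium-pressure Hg lamp, Pyrex filter), MeOH, 0–10 °C, argon
Reagents that add atoms: methanol, CO
Why: Excitation of the ring-locked s-Z α-diazoketone expels N2 with 1,2-shift of C6 from the carbonyl carbon C7a to the diazo carbon C7 (photochemical Wolff rearrangement), and methanol traps cyclobutylketene 20 as the C7a methyl ester. The closest known reaction type is the photochemical ring contraction of 2-diazocyclopentanones to cyclobutanecarboxylic esters. The four-membered ring C6–C7–C9–C8 closes by this ring-contracting 1,2-alkyl shift and not by cyclisation of a chain, and C6 migrates with retention, so the chain stays cis to propyl. The new centre C7 is set by protonation of the ester enol from the face away from the benzo ring, whose peri C–H lies over the other face, which should place the ester trans to the C6 chain; this configuration is not relied on because step 11 equilibrates it. The step needs the C6 shift to outrun carbene chemistry (O–H insertion into methanol, 1,2-shift of aryl or oxygen from C9), and the ring-enforced s-Z geometry, which favours the concerted shift, together with the absence of hydrogen on C9, should secure this. C6 is the only carbon on the carbonyl carbon that can migrate, so the regiochemistry of the contraction is fixed by the position of the diazo group.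

Step 11
Reactants: 21 methyl (1R,2R,3S,4R)-3-(4-methoxy-4-oxobutyl)-4-propyl-3'H-spiro[cyclobutane-1,1'-isobenzofuran]-2-carboxylate
Product: 23 cis-fused ring-B β-keto ester (ketone C7a; methyl ester on C3a; 6S,7S,8R,9R; keto–enol mixture at C3a), via all-cis diester 22 (not isolated)
Conditions: NaOMe (3 equiv), MeOH/toluene, 70 °C; then 1 M HCl, 0 °C
Reagents that add atoms: none
Why: Methoxide should equilibrate C7 through its ester enolate (rapidly reprotonated in methanol), and only the cis diester can undergo Dieckmann condensation of the chain enolate onto the C7 ester, so the stabilised β-keto ester enolate acts as the sink and fixes the cis ring fusion.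

Step 12
Reactants: 23 cis-fused ring-B β-keto ester
Product: 24 enol triflate (C7a–OTf; methyl ester on C3a; 6S,7S,8R,9R)
Conditions: Tf2O, iPr2NEt, CH2Cl2, −78 → 0 °C
Reagents that add atoms: trifluoromethanesulfonic anhydride, O=S(=O)(OS(=O)(=O)C(F)(F)F)C(F)(F)F
Why: O-Sulfonylation of the ester-conjugated enol of a cyclic β-keto ester should give the C7a=C3a vinyl triflate without touching C7.

Step 13
Reactants: 24 enol triflate
Product: 25 dimethyl ring-B ene-diester (CO2Me on C7a and on C3a; 6S,7R,8R,9R)
Conditions: Pd(OAc)2 (5 mol %), dppp, CO (1 atm), Et3N, MeOH/DMF, 60 °C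
Reagents that add atoms: carbon monoxide, [C-]#[O+]; methanol, CO
Why: Palladium-catalysed methoxycarbonylation of a vinyl triflate (oxidative addition, CO insertion, methanolysis) should install the C1 carboxyl carbon on C7a.

Step 14
Reactants: 25 dimethyl ring-B ene-diester
Product: 27 ring-B cyclic anhydride with spiro-phthalan (6S,7R,8R,9R), via diacid 26 (not isolated)
Conditions: LiOH, THF/MeOH/H2O, 50 °C; 1 M HCl; then Ac2O, 60 °C
Reagents that add atoms: lithium hydroxide, [Li+].[OH-]
Why: Saponification followed by dehydration should give the anhydride readily because a tetrasubstituted cis-ene-diacid closes to its five-membered anhydride, which is also the thermodynamic position of the double bond.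

Step 15
Reactants: 27 ring-B cyclic anhydride with spiro-phthalan
Product: 28 ring-B cyclic anhydride with spiro-phthalide (6S,7R,8R,9R)
Conditions: CrO3 (5 mol %), H5IO6 (3 equiv), MeCN, 0 °C → rt
Reagents that add atoms: periodic acid, OI(=O)(O)(O)(O)O
Why: CrO3-catalysed benzylic oxidation with periodic acid converts cyclic benzylic ethers into lactones, and the electron-poor anhydride alkene with its deactivated allylic C–H bonds should not compete.

Step 16
Reactants: 28 ring-B cyclic anhydride with spiro-phthalide; 29 butylmagnesium bromide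
Product: 30 3-butyl-3-hydroxy butenolide (hydroxy lactone; C3 epimers in equilibrium with the keto acid; 6S,7R,8R,9R)
Conditions: THF, −78 °C; then 1 M HCl
Reagents that add atoms: none
Why: Grignard mono-addition to a cyclic anhydride should occur at the C3 carbonyl, flanked only by C4H2, rather than at C1 next to C7 and the spiro centre, the carboxylate formed blocks a second addition, the phthalide is less electrophilic, and the keto acid closes to the hydroxy lactone on acidification.

Step 17
Reactants: 30 3-butyl-3-hydroxy butenolide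
Product: 31 target CNP0248594.2 ((Z)-butylidene butenolide; 6S,7R,8R,9R)
Conditions: TsOH·H2O (cat.), toluene, 80 °C, 4 Å molecular sieves
Reagents that add atoms: none
Why: Acid-catalysed dehydration of the hemiketal-type hydroxy lactone should give the exocyclic alkene as the thermodynamically preferred (Z) isomer, with the propyl chain turned away from C4.

**Compound list**
1 | cyclopent-4-ene-1,3-dione | O=C1C=CC(=O)C1 | starting material
2 | 8,8-dimethyl-6,10-dioxaspiro[4.5]dec-3-en-2-one | O=C1C=CC2(C1)OCC(C)(C)CO2 | intermediate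
3 | methyl 4-iodobutanoate | COC(=O)CCCI | starting material
4 | bis(4-methoxy-4-oxobutyl)zinc | COC(=O)CCC[Zn]CCCC(=O)OC | intermediate
5 | propanal | CCC=O | starting material
6 | alkylzinc enolate of the conjugate adduct (C6 S) | COC(=O)CCC[C@@H]1C2(OCC(C)(C)CO2)CC(O[Zn]CCCC(=O)OC)=C1 | intermediate (not isolated)
7 | methyl 4-[(1S,2R)-2-(1-hydroxypropyl)-8,8-dimethyl-3-oxo-6,10-dioxaspiro[4.5]decan-1-yl]butanoate (carbinol epimers) | COC(=O)CCC[C@@H]1C2(OCC(C)(C)CO2)CC(=O)[C@H]1C(O)CC | intermediate
8 | methanesulfonate of 7 | COC(=O)CCC[C@@H]1C2(OCC(C)(C)CO2)CC(=O)[C@H]1C(OS(C)(=O)=O)CC | intermediate (not isolated)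
9 | methyl 4-[(1S,2E)-8,8-dimethyl-3-oxo-2-propylidene-6,10-dioxaspiro[4.5]decan-1-yl]butanoate | CC/C=C1/C(=O)CC2(OCC(C)(C)CO2)[C@H]1CCCC(=O)OC | intermediate
10 | methyl 4-[(1S,2R)-8,8-dimethyl-3-oxo-2-propyl-6,10-dioxaspiro[4.5]decan-1-yl]butanoate | COC(=O)CCC[C@@H]1C2(OCC(C)(C)CO2)CC(=O)[C@@H]1CCC | intermediate
11 | (2-bromophenyl)methanol | OCc1ccccc1Br | starting material
12 | lithium (2-lithiophenyl)methanolate | [Li]OCc1ccccc1[Li] | intermediate (not isolated)
13 | dichlorocerium aryl reagent from 12 | [Li]OCc1ccccc1[Ce](Cl)Cl | intermediate (not isolated)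
14 | methyl 4-[(1S,2R,3S)-3-hydroxy-3-[2-(hydroxymethyl)phenyl]-8,8-dimethyl-2-propyl-6,10-dioxaspiro[4.5]decan-1-yl]butanoate | COC(=O)CCC[C@@H]1C2(OCC(C)(C)CO2)C[C@@](O)(c3ccccc3CO)[C@@H]1CCC | intermediate
15 | primary benzylic methanesulfonate of 14 | COC(=O)CCC[C@@H]1C2(OCC(C)(C)CO2)C[C@@](O)(c3ccccc3COS(C)(=O)=O)[C@@H]1CCC | intermediate (not isolated)
16 | methyl 4-[(3'S,4'R,5'S)-5,5-dimethyl-4'-propyl-3''H-dispiro[1,3-dioxane-2,1'-cyclopentane-3',1''-isobenzofuran]-5'-yl]butanoate | COC(=O)CCC[C@@H]1C2(OCC(C)(C)CO2)C[C@]3(OCc4ccccc43)[C@@H]1CCC | intermediate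
17 | methyl 4-[(1S,2R,3S)-4-oxo-2-propyl-3'H-spiro[cyclopentane-1,1'-isobenzofuran]-3-yl]butanoate | COC(=O)CCC[C@@H]1C(=O)C[C@]2(OCc3ccccc32)[C@@H]1CCC | intermediate
18 | C7-trifluoroacetyl derivative of 17 (C7 epimers and enol) | COC(=O)CCC[C@@H]1C(=O)C(C(=O)C(F)(F)F)[C@]2(OCc3ccccc32)[C@@H]1CCC | intermediate (not isolated)
19 | methyl 4-[(1S,2R,3S)-5-diazo-4-oxo-2-propyl-3'H-spiro[cyclopentane-1,1'-isobenzofuran]-3-yl]butanoate | COC(=O)CCC[C@@H]1C(=O)C(=[N+]=[N-])[C@]2(OCc3ccccc32)[C@@H]1CCC | intermediate
20 | cyclobutylidene ketene from 19 | COC(=O)CCC[C@H]1[C@@H](CCC)[C@@]2(OCc3ccccc32)C1=C=O | intermediate (not isolated)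
21 | methyl (1R,2R,3S,4R)-3-(4-methoxy-4-oxobutyl)-4-propyl-3'H-spiro[cyclobutane-1,1'-isobenzofuran]-2-carboxylate | COC(=O)CCC[C@H]1[C@@H](CCC)[C@@]2(OCc3ccccc32)[C@@H]1C(=O)OC | intermediate
22 | methyl (1R,2S,3S,4R)-3-(4-methoxy-4-oxobutyl)-4-propyl-3'H-spiro[cyclobutane-1,1'-isobenzofuran]-2-carboxylate (all-cis) | COC(=O)CCC[C@H]1[C@@H](CCC)[C@@]2(OCc3ccccc32)[C@H]1C(=O)OC | intermediate (not isolated)
23 | cis-fused ring-B β-keto ester (6S,7S,8R,9R; C3a undefined) | COC(=O)C1CC[C@H]2[C@@H](CCC)[C@@]3(OCc4ccccc43)[C@H]2C1=O | intermediate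
24 | ring-B enol triflate (6S,7S,8R,9R) | FC(F)(F)S(=O)(=O)OC1=C(C(=O)OC)CC[C@H]2[C@@H](CCC)[C@@]3(OCc4ccccc43)[C@@H]12 | intermediate
25 | dimethyl ring-B ene-diester (6S,7R,8R,9R) | COC(=O)C1=C(C(=O)OC)CC[C@H]2[C@@H](CCC)[C@@]3(OCc4ccccc43)[C@@H]12 | intermediate
26 | ring-B ene-diacid (6S,7R,8R,9R) | OC(=O)C1=C(C(=O)O)CC[C@H]2[C@@H](CCC)[C@@]3(OCc4ccccc43)[C@@H]12 | intermediate (not isolated)
27 | ring-B cyclic anhydride with spiro-phthalan (6S,7R,8R,9R) | O=C1OC(=O)C2=C1CC[C@H]1[C@@H](CCC)[C@@]3(OCc4ccccc43)[C@@H]21 | intermediate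
28 | ring-B cyclic anhydride with spiro-phthalide (6S,7R,8R,9R) | O=C1OC(=O)C2=C1CC[C@H]1[C@@H](CCC)[C@@]3(OC(=O)c4ccccc43)[C@@H]21 | intermediate
29 | butylmagnesium bromide | CCCC[Mg]Br | starting material
30 | 3-butyl-3-hydroxy butenolide (C3 epimers; 6S,7R,8R,9R) | CCCCC1(O)OC(=O)C2=C1CC[C@H]1[C@@H](CCC)[C@@]3(OC(=O)c4ccccc43)[C@@H]21 | intermediate
31 | CNP0248594.2 ((Z)-butylidene; 6S,7R,8R,9R) | CCC/C=C1\OC(=O)C2=C1CC[C@H]1[C@@H](CCC)[C@@]3(OC(=O)c4ccccc43)[C@@H]21 | target

Total step count: 17. Longest linear sequence: 16 steps (steps 1 and 3–17, from compound 1).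

**Steps most likely to fail**

Step 10. The process at risk is leakage from the concerted shift to a free carbene, which can insert into the O–H bond of methanol or take up the aryl group or the oxygen from C9; the strain of the four-membered ring may also slow the shift. The fallback sets out from ketone 17 and comes back at ester 21. Kinetic deprotonation (LiN(SiMe3)2, Me3SiCl, THF, −78 °C) gives the C7 trimethylsilyl enol ether F1. Tosyl azide in MeCN adds to the enol ether, and the adduct loses N2 with the same 1,2-shift of C6 from C7a to C7, now pushed by the nitrogen lone pair and not by a carbene; this is a known azide ring contraction of cyclic enol ethers and should give, after hydrolytic work-up, the ring-contracted N-tosyl cyclobutanecarboxamide F2. N-Methylation (Me3SiCHN2, MeOH) gives the activated N-methyl-N-tosyl carboxamide F3. NaOMe in MeOH should cleave it to methyl ester 21 (with 22), which goes on into step 11 in the same medium.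

Step 16. The process at risk is poor site selectivity between the two anhydride carbonyls, with attack on the phthalide as a further drain. The fallback sets out from enol triflate 24 and comes back at target 31; it tells C3 and C1 apart by their origin instead of by sterics. DIBAL-H (CH2Cl2, −78 °C) reduces the ester to allylic alcohol F4. MnO2 gives enal F5. Butylmagnesium bromide 29 (THF, −78 °C) adds to give the secondary carbinol F6. MnO2 gives butyl ketone F7. CrO3/H5IO6 in MeCN oxidises the phthalan methylene to give phthalide butyl ketone F8. Pd(PPh3)4, CO (1 atm) and Et3N in MeCN then turn the vinyl triflate into an acylpalladium species at C7a, which the enol oxygen of the C3 ketone traps to close the (Z)-butylidene butenolide 31 (carbonylative lactonisation of a β-acyl vinyl triflate).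

Step 3. The process at risk is insufficient enantiofacial control, or slow alkyl transfer, with this functionalised zinc reagent and an enolisable aldehyde. The fallback sets out from 2, 4 and 5 and comes back at enone 9; it replaces asymmetric catalysis by resolution. With PPh3 as achiral ligand for Cu(OTf)2 the same tandem reaction gives the racemic zinc enolate, that is 6 with the enantiomeric zinc enolate F9, and then the racemic aldol, that is 7 with the enantiomeric aldol F10. Dehydration as in step 4 passes through the racemic mesylate, that is 8 with the enantiomeric mesylate F11, and gives the racemic enone, that is 9 with the enantiomeric enone F12. Preparative supercritical-fluid chromatography on a chiral stationary phase then delivers 9.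

**Further compounds**
F1 | step 10 | C7 trimethylsilyl enol ether of 17 | COC(=O)CCC[C@@H]1C(O[Si](C)(C)C)=C[C@]2(OCc3ccccc32)[C@@H]1CCC
F2 | step 10 | ring-contracted N-tosyl cyclobutanecarboxamide (C7 epimers) | COC(=O)CCC[C@H]1[C@@H](CCC)[C@@]2(OCc3ccccc32)C1C(=O)NS(=O)(=O)c1ccc(C)cc1
F3 | step 10 | N-methyl-N-tosyl cyclobutanecarboxamide (C7 epimers) | COC(=O)CCC[C@H]1[C@@H](CCC)[C@@]2(OCc3ccccc32)C1C(=O)N(C)S(=O)(=O)c1ccc(C)cc1
F4 | step 16 | allylic alcohol from 24 (CH2OH on C3a) | FC(F)(F)S(=O)(=O)OC1=C(CO)CC[C@H]2[C@@H](CCC)[C@@]3(OCc4ccccc43)[C@@H]12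
F5 | step 16 | enal (CHO on C3a) | FC(F)(F)S(=O)(=O)OC1=C(C=O)CC[C@H]2[C@@H](CCC)[C@@]3(OCc4ccccc43)[C@@H]12
F6 | step 16 | secondary carbinol (1-hydroxypentyl on C3a; epimers) | FC(F)(F)S(=O)(=O)OC1=C(C(O)CCCC)CC[C@H]2[C@@H](CCC)[C@@]3(OCc4ccccc43)[C@@H]12
F7 | step 16 | butyl ketone (pentanoyl on C3a) | FC(F)(F)S(=O)(=O)OC1=C(C(=O)CCCC)CC[C@H]2[C@@H](CCC)[C@@]3(OCc4ccccc43)[C@@H]12
F8 | step 16 | phthalide butyl ketone | FC(F)(F)S(=O)(=O)OC1=C(C(=O)CCCC)CC[C@H]2[C@@H](CCC)[C@@]3(OC(=O)c4ccccc43)[C@@H]12
F9 | step 3 | enantiomer of zinc enolate 6 | COC(=O)CCC[C@H]1C2(OCC(C)(C)CO2)CC(O[Zn]CCCC(=O)OC)=C1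
F10 | step 3 | enantiomer of aldol 7 | COC(=O)CCC[C@H]1C2(OCC(C)(C)CO2)CC(=O)[C@@H]1C(O)CC
F11 | step 3 | enantiomer of mesylate 8 | COC(=O)CCC[C@H]1C2(OCC(C)(C)CO2)CC(=O)[C@@H]1C(OS(C)(=O)=O)CC
F12 | step 3 | enantiomer of enone 9 | CC/C=C1/C(=O)CC2(OCC(C)(C)CO2)[C@@H]1CCCC(=O)OC
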